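The cyclobutane C1–C4 is a twofold-symmetric μ-truxinate. Carboxyl-bearing C1 and C2 are trans and aryl-bearing C3 and C4 are trans, yet each aryl is cis to the neighbouring carboxyl (C4/C1, C3/C2). This is the anti head-to-head dimer of a Z-locked caffeate, so the free ortho C–H of each ring-bound catechol carries a temporary lactone oxygen. Triplet-sensitised [2+2] photodimerisation of 6,7-bis(benzyloxy)coumarin forges C1–C2, C3–C4 and all four ring stereocentres at once. The two aryl lactones then act as built-in active esters towards the (R)-danshensu alkoxide, which also resolves the core. The freed phenols leave as triflates in the closing hydrogenolysis.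

Key step: step 2

Assumption: step 2 gives 4 as a racemate (names and SMILES of 3 and 4 show the enantiomer that is carried on), and the core configuration is fixed when the two diastereomers formed with enantiopure 6 are separated in step 4, the assignment to be settled by X-ray or ECD analysis.

Step 1
Reactants: 1 esculetin (6,7-dihydroxycoumarin)
Product: 2 6,7-bis(benzyloxy)coumarin
Conditions: BnBr (2.3 equiv), K2CO3, DMF, 50 °C
Reagents that add atoms: benzyl bromide, BrCc1ccccc1
Why: Williamson ether synthesis, in which both phenoxides of 1 are alkylated by SN2 on benzyl bromide while the lactone is inert to anhydrous carbonate and no stereocentre is involved.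

Step 2
Reactants: 2 6,7-bis(benzyloxy)coumarin (two molecules)
Product: 4 racemic anti head-to-head photodimer (6aR,6bR,12bR,12cR)-2,3,10,11-tetrakis(benzyloxy)-6a,6b,12b,12c-tetrahydrocyclobuta[1,2-c:4,3-c']dichromene-6,7-dione, via triplet 1,4-biradical 3 (not isolated)
Conditions: [Ir(dF(CF3)ppy)2(dtbbpy)]PF6 (1 mol %), degassed CH2Cl2 (0.3 M), 450 nm LEDs, 25 °C
Reagents that add atoms: none
Why: Triplet energy transfer from the photoexcited iridium complex populates the planar π,π* triplet of 2, whose coumarin C3 bonds to C3 of a ground-state molecule (the C1–C2 bond of the target) to give biradical 3, and after intersystem crossing 3 collapses by C4–C4' recombination (the C3–C4 bond). The closest known reaction type is the triplet-sensitised [2+2] photodimerisation of coumarins to their anti head-to-head dimers, run here with a visible-light sensitiser so that 2, expected to be transparent above about 400 nm, never reaches the singlet state from which syn dimers arise. The only ring closed is the cyclobutane, by a stepwise [2+2] cycloaddition that ends in 1,4-biradical recombination. C1/C4 and C2/C3 are set cis by the temporary rings, since each pair is the fusion bond of a rigid benzo-annulated six-membered lactone that admits only cis fusion, so the Z geometry of the masked caffeate survives a non-concerted mechanism. C1/C2 and C3/C4 are set trans because 3 closes from the conformer that keeps the two benzopyranone planes and their carbonyl dipoles on opposite faces of the nascent ring, whereas nothing controls the absolute sense, so 4 is racemic and the sense is selected in step 4. The step needs head-to-head over head-to-tail and anti over syn selectivity: the first is secured by the 3,3'-union being the only one that leaves both spins benzylic and para to a 7-alkoxy donor, the second by exclusive triplet population, and the saturated product can no longer accept energy from the sensitiser, so it is not cleaved again.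

Step 3
Reactants: 5 sodium (R)-3-(3,4-dihydroxyphenyl)lactate (sodium danshensu)
Product: 6 benzyl (R)-3-[3,4-bis(benzyloxy)phenyl]-2-hydroxypropanoate
Conditions: BnBr (3.3 equiv), K2CO3, DMF, rt
Reagents that add atoms: benzyl bromide, BrCc1ccccc1
Why: Carbonate ionises only the two phenols beside the carboxylate, so SN2 benzylation (Williamson etherification plus carboxylate alkylation) leaves the far less acidic secondary alcohol free and the (R)-centre from the chiral pool untouched.

Step 4
Reactants: 4 racemic anti head-to-head photodimer; 6 benzyl (R)-3-[3,4-bis(benzyloxy)phenyl]-2-hydroxypropanoate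
Product: 9 bis{(1R)-1-[(benzyloxy)carbonyl]-2-[3,4-bis(benzyloxy)phenyl]ethyl} (1R,2R,3R,4R)-3,4-bis[4,5-bis(benzyloxy)-2-(trifluoromethylsulfonyloxy)phenyl]cyclobutane-1,2-dicarboxylate, via lithium alkoxide 7 (not isolated), via dilithium bis(phenoxide) 8 (not isolated)
Conditions: 6 (2.3 equiv), LiN(SiMe3)2 (2.2 equiv), THF, −78 °C; add 4, −78 to −20 °C; PhNTf2 (2.5 equiv), −20 °C to rt; aq NH4Cl; chromatographic separation of the two diastereomers on SiO2
Reagents that add atoms: N-phenylbis(trifluoromethanesulfonimide), O=S(=O)(N(c1ccccc1)S(=O)(=O)C(F)(F)F)C(F)(F)F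
Why: Alkoxide 7 opens both aryl-lactone carbonyls of 4 by acyl–oxygen cleavage (alkoxide transesterification of an aryl ester, driven by release of the less basic phenoxide 8), O-triflation with PhNTf2 then blocks relactonisation without touching any ring stereocentre, and because 6 is a single (R)-enantiomer the two enantiomers of 4 emerge as diastereomers from which the (1R,2R,3R,4R) compound 9 is separated.

Step 5
Reactants: 9 bis(triflate) diester
Product: 10 target CNP0163929.1, bis[(1R)-1-carboxy-2-(3,4-dihydroxyphenyl)ethyl] (1R,2R,3R,4R)-3,4-bis(3,4-dihydroxyphenyl)cyclobutane-1,2-dicarboxylate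
Conditions: H2 (4 bar), 10% Pd/C, Et3N (5 equiv), THF–MeOH, rt; dilute HCl under Ar; reversed-phase chromatography
Reagents that add atoms: none
Why: Heterogeneous hydrogenolysis cleaves the ten benzylic C–O bonds and, with Et3N as acid scavenger, also the two aryl C–OTf bonds (catalytic hydrodeoxygenation of aryl triflates), while no stereocentre carries a benzylic C–O bond and the cyclobutane C–C bonds should resist Pd/C at room temperature.

Compound list
1 | esculetin (6,7-dihydroxycoumarin) | O=c1ccc2cc(O)c(O)cc2o1 | starting material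
2 | 6,7-bis(benzyloxy)coumarin | O=c1ccc2cc(OCc3ccccc3)c(OCc3ccccc3)cc2o1 | intermediate
3 | triplet bis-benzylic 1,4-biradical, 3,3'-linked bis[6,7-bis(benzyloxy)-2-oxochroman-4-yl], (3R,3'R) drawn, racemic | O=C1Oc2cc(OCc3ccccc3)c(OCc3ccccc3)cc2[CH][C@@H]1[C@H]1[CH]c2cc(OCc3ccccc3)c(OCc3ccccc3)cc2OC1=O | intermediate
4 | anti head-to-head photodimer of 2, both lactones cis-fused on opposite faces of the cyclobutane, (6aR,6bR,12bR,12cR) drawn, racemic | O=C1Oc2cc(OCc6ccccc6)c(OCc6ccccc6)cc2[C@H]3[C@@H]1[C@@H]4C(=O)Oc5cc(OCc6ccccc6)c(OCc6ccccc6)cc5[C@H]34 | intermediate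
5 | sodium (R)-3-(3,4-dihydroxyphenyl)lactate (sodium danshensu) | O[C@H](Cc1ccc(O)c(O)c1)C(=O)[O-].[Na+] | starting material
6 | benzyl (R)-3-[3,4-bis(benzyloxy)phenyl]-2-hydroxypropanoate | O[C@H](Cc1ccc(OCc2ccccc2)c(OCc2ccccc2)c1)C(=O)OCc1ccccc1 | intermediate
7 | lithium alkoxide of 6 | [Li+].[O-][C@H](Cc1ccc(OCc2ccccc2)c(OCc2ccccc2)c1)C(=O)OCc1ccccc1 | intermediate
8 | dilithium bis(phenoxide) of the doubly ring-opened diester, (1R,2R,3R,4R) core drawn | O=C(O[C@H](Cc1ccc(OCc2ccccc2)c(OCc2ccccc2)c1)C(=O)OCc1ccccc1)[C@H]1[C@H](C(=O)O[C@H](Cc2ccc(OCc3ccccc3)c(OCc3ccccc3)c2)C(=O)OCc2ccccc2)[C@H](c2cc(OCc3ccccc3)c(OCc3ccccc3)cc2[O-])[C@H]1c1cc(OCc2ccccc2)c(OCc2ccccc2)cc1[O-].[Li+].[Li+] | intermediate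
9 | bis(triflate) diester, (1R,2R,3R,4R) core with two (R)-danshensu benzyl ester units | O=C(O[C@H](Cc1ccc(OCc2ccccc2)c(OCc2ccccc2)c1)C(=O)OCc1ccccc1)[C@H]1[C@H](C(=O)O[C@H](Cc2ccc(OCc3ccccc3)c(OCc3ccccc3)c2)C(=O)OCc2ccccc2)[C@H](c2cc(OCc3ccccc3)c(OCc3ccccc3)cc2OS(=O)(=O)C(F)(F)F)[C@H]1c1cc(OCc2ccccc2)c(OCc2ccccc2)cc1OS(=O)(=O)C(F)(F)F | intermediate
10 | CNP0163929.1, bis[(1R)-1-carboxy-2-(3,4-dihydroxyphenyl)ethyl] (1R,2R,3R,4R)-3,4-bis(3,4-dihydroxyphenyl)cyclobutane-1,2-dicarboxylate | O=C(O[C@H](Cc1ccc(O)c(O)c1)C(=O)O)[C@H]1[C@H](C(=O)O[C@H](Cc2ccc(O)c(O)c2)C(=O)O)[C@H](c2ccc(O)c(O)c2)[C@H]1c1ccc(O)c(O)c1 | target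

Total step count: 5. Longest linear sequence: 4 steps (1 → 2 → 4 → 9 → 10, steps 1, 2, 4 and 5).

Steps most likely to fail

**Step 2.**
- Risk: energy transfer to the electron-rich chromophore may be slow. The bimolecular capture of the triplet may also leak into head-to-tail or syn pairing.
- Fallback: run the cycloaddition intramolecularly instead of intermolecularly.
- Setting out from 1, the more acidic 7-OH is benzylated selectively (BnBr 1 equiv, KHCO3, DMF) to give 7-benzyloxy-6-hydroxycoumarin F1.
- Two molecules of F1 are joined through O6 with 1,3-bis(bromomethyl)benzene (K2CO3, DMF) to give the m-xylylene-tethered bis(coumarin) F2.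
- Sensitised irradiation at high dilution should close the same two bonds inside the tether and give the tethered anti head-to-head photoadduct F3 (racemic).
- Head-to-tail pairing is out of reach of the tether. The tether span fits the O6···O6' separation estimated from models for the anti geometry (about 6 Å).
- F3 is opened with 7 and triflated as in step 4 to give the tethered bis(triflate) diester F4, after separation of diastereomers.
- The hydrogenolysis of step 5 also cleaves the two benzylic C–O bonds of the tether, so the fallback comes back to the route at 10.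

**Step 4.**
- Risk: relactonisation may outrun the triflate trap with the hindered secondary alkoxide. Base may epimerise C1/C2 towards the all-trans array, or the diastereomers may resolve poorly.
- Fallback: decouple ring opening from introduction of the chiral alcohol.
- Setting out from 4, lithium allyloxide (allyl alcohol, LiN(SiMe3)2, THF, −78 °C) followed by PhNTf2 gives the diallyl ester bis(triflate) F5 (racemic).
- Tsuji–Trost deallylation (Pd(PPh3)4 cat., morpholine, THF, rt) gives the diacid bis(triflate) F6.
- Steglich esterification with 6 (EDC·HCl, DMAP cat., CH2Cl2, 0 °C) and separation of the diastereomers comes back to the route at 9.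

**Step 5.**
- Risk: hydrogenolysis of the C–OTf bonds may stall on the electron-rich, ortho-hindered rings once the benzyl ethers have fallen. The amine may also slow O-debenzylation.
- Fallback: separate the two reductions.
- Setting out from 9, homogeneous transfer reduction of the aryl triflates (Pd(OAc)2, dppf, HCO2H, Et3N, DMF, 60 °C) leaves all benzyl groups in place and gives the decabenzyl compound F7.
- Neutral hydrogenolysis of F7 (H2, 10% Pd/C, THF–MeOH, rt) comes back to the route at 10.

Further compounds
F1 | step 2 | 7-benzyloxy-6-hydroxycoumarin | O=c1ccc2cc(O)c(OCc3ccccc3)cc2o1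
F2 | step 2 | 1,3-bis{[(7-benzyloxy-2-oxo-2H-chromen-6-yl)oxy]methyl}benzene | O=c1ccc2cc(OCc3cccc(COc4cc5ccc(=O)oc5cc4OCc4ccccc4)c3)c(OCc3ccccc3)cc2o1
F3 | step 2 | m-xylylene-tethered anti head-to-head photoadduct, racemic, enantiomer corresponding to 4 drawn | O=C1Oc2cc(OCc6ccccc6)c(OCc7cccc(c7)CO8)cc2[C@H]3[C@@H]1[C@@H]4C(=O)Oc5cc(OCc6ccccc6)c8cc5[C@H]34
F4 | step 2 | m-xylylene-tethered bis(triflate) diester, (1R,2R,3R,4R) core with two (R)-danshensu benzyl ester units | O=C(O[C@H](Cc1ccc(OCc2ccccc2)c(OCc2ccccc2)c1)C(=O)OCc1ccccc1)[C@H]1[C@H](C(=O)O[C@H](Cc2ccc(OCc3ccccc3)c(OCc3ccccc3)c2)C(=O)OCc2ccccc2)[C@H](c2cc(OCc3cccc(c3)CO4)c(OCc3ccccc3)cc2OS(=O)(=O)C(F)(F)F)[C@H]1c1cc4c(OCc2ccccc2)cc1OS(=O)(=O)C(F)(F)F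
F5 | step 4 | diallyl 3,4-bis[4,5-bis(benzyloxy)-2-(trifluoromethylsulfonyloxy)phenyl]cyclobutane-1,2-dicarboxylate, racemic, (1R,2R,3R,4R) drawn | O=C(OCC=C)[C@H]1[C@H](C(=O)OCC=C)[C@H](c2cc(OCc3ccccc3)c(OCc3ccccc3)cc2OS(=O)(=O)C(F)(F)F)[C@H]1c1cc(OCc2ccccc2)c(OCc2ccccc2)cc1OS(=O)(=O)C(F)(F)F
F6 | step 4 | 3,4-bis[4,5-bis(benzyloxy)-2-(trifluoromethylsulfonyloxy)phenyl]cyclobutane-1,2-dicarboxylic acid, racemic, (1R,2R,3R,4R) drawn | O=C(O)[C@H]1[C@H](C(=O)O)[C@H](c2cc(OCc3ccccc3)c(OCc3ccccc3)cc2OS(=O)(=O)C(F)(F)F)[C@H]1c1cc(OCc2ccccc2)c(OCc2ccccc2)cc1OS(=O)(=O)C(F)(F)F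
F7 | step 5 | decabenzyl derivative of 10 (eight benzyl ethers, two benzyl esters), (1R,2R,3R,4R) core | O=C(O[C@H](Cc1ccc(OCc2ccccc2)c(OCc2ccccc2)c1)C(=O)OCc1ccccc1)[C@H]1[C@H](C(=O)O[C@H](Cc2ccc(OCc3ccccc3)c(OCc3ccccc3)c2)C(=O)OCc2ccccc2)[C@H](c2ccc(OCc3ccccc3)c(OCc3ccccc3)c2)[C@H]1c1ccc(OCc2ccccc2)c(OCc2ccccc2)c1
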